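Ring numbering used throughout: C1(OAc)–C2(OH)(COC10H21)–C3(OAc)–C4=C5.
- **Cuts:** the C2–OH and side-chain C=O pair goes back to an exocyclic C2=CH–C10H21 alkene, and C1–OAc goes back to a ring ketone. That cyclopentenone is then cut at C1–C5 and C2–C3 together.
- **Fragments:** 1-ethoxytrideca-1,2-diene supplies C1, C2 and the whole side chain. (E)-3-oxoprop-1-enyl pivalate supplies C5, C4 and C3 with its oxygen.
- **Enabling feature:** oxygen on C1 and C3, plus an exocyclic carbon of carbonyl rank on C2, lets the five ring carbons be written as a pentadienyl cation C3–C4–C5–C1–C2 whose C2 end is the central carbon of an allene.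
- **Forward order:** both fragments are made, the ring is built in one flask (addition forms C1–C5, electrocyclisation forms C2–C3), and then come ketone reduction with pivalate removal, acetylation, osmylation and oxidation. The helpers (ethyl ether, pivalate) leave in steps 3 and 4.
- **Stereochemistry:** C3 is formed as a racemate, C1 is set by hydride attack anti to the C3 oxygen, and C2 is set by osmylation anti to both acetates. The side-chain carbinol is erased at the end, which gives the meso target.

Key step: step 3

Assumption: the descriptors of the target describe the meso isomer (both acetates cis to each other and to the undecanoyl group, tertiary OH trans), so racemic intermediates suffice. Each SMILES of a racemate shows one enantiomer.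

Step 1
Reactants: 1 decylmagnesium bromide; 2 3,3-diethoxyprop-1-yne
Product: 3 1-ethoxytrideca-1,2-diene (racemic)
Conditions: CuBr (5 mol %), P(OEt)3 (10 mol %), Et2O, −20 to 0 °C; then H2O
Reagents that add atoms: none
Why: Copper-catalysed SN2′ substitution of a propargylic acetal by a Grignard reagent puts the decyl group on the alkyne terminus and expels one ethoxide, which is the standard entry to 3-alkyl-1-alkoxyallenes, and the racemic axial chirality is erased later.

Step 2
Reactants: 4 tetrabutylammonium (E)-3-oxoprop-1-en-1-olate (malondialdehyde tetrabutylammonium salt)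
Product: 5 (E)-3-oxoprop-1-en-1-yl pivalate
Conditions: t-BuCOCl, CH2Cl2, 0 °C
Reagents that add atoms: pivaloyl chloride, CC(C)(C)C(=O)Cl
Why: O-acylation of the malondialdehyde enolate by an acyl chloride gives the E enol ester, as known for benzoyl chloride, and the tert-butyl group is chosen to shield the ester carbonyl in step 3.

Step 3
Reactants: 3 1-ethoxytrideca-1,2-diene; 5 (E)-3-oxoprop-1-en-1-yl pivalate
Product: 11 (±)-(5Z)-4-oxo-5-undecylidenecyclopent-2-en-1-yl pivalate, via lithioallene 6 (not isolated), via lithium alkoxide 7 (not isolated), via allylic trifluoroacetate 8 (not isolated), via pentadienyl cation 9 (not isolated), via ethoxyallyl cation 10 (not isolated)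
Conditions: n-BuLi, THF, −78 °C; 5, −78 °C; 2,6-lutidine, (CF3CO)2O (1.05 equiv), −78 to 0 °C; aq NaHCO3
Reagents that add atoms: water, O
Why: Proposed new method: lithiation of 3 at the oxygen-bearing allene carbon (6) and 1,2-addition to the aldehyde of 5 form C1–C5 (7); trifluoroacetylation (8) and ionisation give cation 9, which spans all five ring carbons and closes C2–C3 between the central allene carbon and the enol-ester carbon, and water on quench hydrolyses the ethoxyallyl cation 10 to the enone. The closest known reactions are the cationic cyclopentannelation of 1-lithio-1-alkoxyallenes with enones (carbinol, (CF3CO)2O, 2,6-lutidine; the allene-ether variant of the Nazarov cyclisation) and the Piancatelli rearrangement, whose pentadienyl cation carries oxygen at the same two positions; new here are the secondary, enal-derived carbinol and the acyloxy group on the closing terminus. The only ring formed is the cyclopentene, closed by a thermally allowed conrotatory 4π electrocyclisation, driven by loss of the cumulated double bond and by the ethoxy group, which sits on a nodal carbon of 9 but on a charged terminus of 10. The single new stereocentre C3 needs no control (racemate), and the Z geometry expected from outward rotation of the decyl group is of no consequence, because both alkene isomers give the same racemic diol after step 4. The step needs attack of 6 on the aldehyde and not on the ester (tert-butyl shielding, −78 °C), O-acylation of the preformed alkoxide and not C-acylation of the enol ether (one equivalent of anhydride), and access to the U-shaped conformer of 9, which the weakly donating pivaloyloxy group (low C4–C5 double-bond character) and reversible ion-pair return at C5 should allow.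

Step 4
Reactants: 11 (±)-(5Z)-4-oxo-5-undecylidenecyclopent-2-en-1-yl pivalate
Product: 13 (±)-cis-2-undecylidenecyclopent-4-ene-1,3-diol, via cis-hydroxy pivalate 12 (not isolated)
Conditions: i-Bu2AlH (4 equiv), CH2Cl2, −78 to −20 °C; aq potassium sodium tartrate
Reagents that add atoms: none
Why: 1,2-Reduction of a 4-acyloxycyclopent-2-enone by i-Bu2AlH occurs from the face opposite the C3 pivalate, which sets C1–OH cis to C3–O as in related 4-oxygenated cyclopentenones, and excess hydride then cleaves the pivalate reductively.

Step 5
Reactants: 13 (±)-cis-2-undecylidenecyclopent-4-ene-1,3-diol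
Product: 14 (±)-cis-2-undecylidenecyclopent-4-ene-1,3-diyl diacetate
Conditions: Ac2O, pyridine, DMAP (cat.), CH2Cl2, 0 °C
Reagents that add atoms: acetic anhydride, CC(=O)OC(C)=O
Why: DMAP-catalysed acetylation of two secondary allylic alcohols runs under basic conditions that avoid ionisation of the doubly allylic C–O bonds and touches no stereocentre.

Step 6
Reactants: 14 (±)-cis-2-undecylidenecyclopent-4-ene-1,3-diyl diacetate
Product: 15 (±)-2-hydroxy-2-(1-hydroxyundecyl)cyclopent-4-ene-1,3-diyl diacetate (C2–OH trans to both acetates)
Conditions: OsO4 (2 mol %), (DHQD)2PHAL and (DHQ)2PHAL (2.5 mol % each), NMO (1.1 equiv), acetone–H2O, 0 °C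
Reagents that add atoms: 4-methylmorpholine N-oxide, C[N+]1([O-])CCOCC1; water, O
Why: Ligand-accelerated catalytic osmylation (syn dihydroxylation) should prefer the trisubstituted exocyclic alkene, the class most accelerated by phthalazine ligands, over the cis-disubstituted ring alkene, and it attacks anti to both allylic acetates, which places C2–OH trans to them, while the 1:1 pair of pseudoenantiomeric ligands offers each enantiomer of 14 a matched catalyst.

Step 7
Reactants: 15 (±)-2-hydroxy-2-(1-hydroxyundecyl)cyclopent-4-ene-1,3-diyl diacetate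
Product: 16 (1R,2r,3S)-2-hydroxy-2-undecanoylcyclopent-4-ene-1,3-diyl diacetate (meso, target)
Conditions: IBX (1.5 equiv), DMSO, rt
Reagents that add atoms: none
Why: IBX oxidises the secondary alcohol of a 1,2-diol to the α-hydroxy ketone without glycol cleavage and leaves the tertiary alcohol and the acetates alone, and removal of the side-chain stereocentre turns the racemate into the single meso target.

Compound list
1 | decylmagnesium bromide | CCCCCCCCCC[Mg]Br | starting material
2 | 3,3-diethoxyprop-1-yne | C#CC(OCC)OCC | starting material
3 | 1-ethoxytrideca-1,2-diene (racemic) | CCCCCCCCCCC=C=COCC | intermediate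
4 | tetrabutylammonium (E)-3-oxoprop-1-en-1-olate | [O-]/C=C/C=O.CCCC[N+](CCCC)(CCCC)CCCC | starting material
5 | (E)-3-oxoprop-1-en-1-yl pivalate | CC(C)(C)C(=O)O/C=C/C=O | intermediate
6 | (1-ethoxytrideca-1,2-dien-1-yl)lithium | CCCCCCCCCCC=C=C([Li])OCC | intermediate
7 | lithium (1E)-4-ethoxy-1-(pivaloyloxy)hexadeca-1,4,5-trien-3-olate (diastereomer mixture) | CCCCCCCCCCC=C=C(OCC)C([O-])/C=C/OC(=O)C(C)(C)C.[Li+] | intermediate
8 | (1E)-4-ethoxy-3-(trifluoroacetoxy)hexadeca-1,4,5-trien-1-yl pivalate | CCCCCCCCCCC=C=C(OCC)C(OC(=O)C(F)(F)F)/C=C/OC(=O)C(C)(C)C | intermediate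
9 | 4-ethoxy-1-(pivaloyloxy)hexadeca-1,4,5-trien-3-ylium (pentadienyl cation) | CCCCCCCCCCC=C=C(OCC)[CH+]/C=C/OC(=O)C(C)(C)C | intermediate
10 | O-ethyl oxocarbenium (1-ethoxyallyl cation) of 11 | CCCCCCCCCC/C=C1\C(=[O+]CC)C=C[C@H]1OC(=O)C(C)(C)C | intermediate
11 | (±)-(5Z)-4-oxo-5-undecylidenecyclopent-2-en-1-yl pivalate | CCCCCCCCCC/C=C1\C(=O)C=C[C@H]1OC(=O)C(C)(C)C | intermediate
12 | cis-4-hydroxy-5-undecylidenecyclopent-2-en-1-yl pivalate (present as its aluminium alkoxide) | CCCCCCCCCC/C=C1\[C@@H](O)C=C[C@H]1OC(=O)C(C)(C)C | intermediate
13 | (±)-cis-2-undecylidenecyclopent-4-ene-1,3-diol | CCCCCCCCCC/C=C1\[C@@H](O)C=C[C@H]1O | intermediate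
14 | (±)-cis-2-undecylidenecyclopent-4-ene-1,3-diyl diacetate | CCCCCCCCCC/C=C1\[C@@H](OC(C)=O)C=C[C@H]1OC(C)=O | intermediate
15 | (±)-2-hydroxy-2-(1-hydroxyundecyl)cyclopent-4-ene-1,3-diyl diacetate | CCCCCCCCCC[C@@H](O)[C@@]1(O)[C@@H](OC(C)=O)C=C[C@H]1OC(C)=O | intermediate
16 | (1R,2r,3S)-2-hydroxy-2-undecanoylcyclopent-4-ene-1,3-diyl diacetate | CCCCCCCCCCC(=O)[C@@]1(O)[C@@H](OC(C)=O)C=C[C@H]1OC(C)=O | target

Total steps: 7. Longest linear sequence: 6 (steps 1, 3, 4, 5, 6, 7).

Steps most likely to fail
1. **Step 3.**
 - Risk: acyl transfer from the enol ester to the organolithium, hydrolytic loss of the allenyl ether, or capture or deprotonation of the cation in an extended conformation before it can close.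
 - Fallback (known chemistry, ring taken from cyclopentadiene instead of being built), from 1 back to 13. Compound 1 is formylated with DMF to undecanal F1. Pyrrolidine-mediated condensation with cyclopentadiene in MeOH gives 6-decylfulvene F2. Tetraphenylporphyrin-sensitised photooxygenation at −78 °C adds singlet oxygen across the ring diene to give 7-undecylidene-2,3-dioxabicyclo[2.2.1]hept-5-ene F3. Thiourea reduces F3 in the same flask to 13.
2. **Step 6.**
 - Risk: competing osmylation of the ring alkene, over-oxidation, or acetyl migration to the new hydroxyl groups.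
 - Fallback, from 14 back to 16. m-CPBA (NaHCO3 buffer, CH2Cl2, 0 °C) responds more steeply to alkene substitution than osmylation does. It should epoxidise the exocyclic alkene anti to the acetates to give 2-decyl-1-oxaspiro[2.4]hept-5-ene-4,7-diyl diacetate F4. Acid-catalysed opening with DMSO (CF3SO3H, then i-Pr2NEt) is productive only at the secondary carbon. It proceeds via the alkoxysulfonium triflate F5, whose base-induced collapse gives 16 with the C2–O bond untouched.
3. **Step 4.**
 - Risk: poor facial selectivity of hydride delivery, conjugate reduction, or ionisation of the doubly allylic alkoxide.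
 - Fallback, from 11 back to 13, sets C1 by inversion instead of by facial bias. Luche reduction (NaBH4, CeCl3·7H2O, MeOH, −78 °C) gives the alcohols. The unwanted trans-4-hydroxy-5-undecylidenecyclopent-2-en-1-yl pivalate F6 is inverted by a Mitsunobu reaction with acetic acid (PPh3, DIAD) to cis-4-acetoxy-5-undecylidenecyclopent-2-en-1-yl pivalate F7. Treatment of F7 with i-Bu2AlH removes both esters to give 13.

Further compounds
F1 | step 3 | undecanal | CCCCCCCCCCC=O
F2 | step 3 | 6-decylfulvene (5-undecylidenecyclopenta-1,3-diene) | CCCCCCCCCCC=C1C=CC=C1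
F3 | step 3 | 7-undecylidene-2,3-dioxabicyclo[2.2.1]hept-5-ene | CCCCCCCCCC/C=C1\[C@@H]2C=C[C@H]1OO2
F4 | step 6 | 2-decyl-1-oxaspiro[2.4]hept-5-ene-4,7-diyl diacetate (oxirane O trans to both acetates) | CCCCCCCCCC[C@H]1O[C@@]12[C@@H](OC(C)=O)C=C[C@H]2OC(C)=O
F5 | step 6 | {1-[2,5-diacetoxy-1-hydroxycyclopent-3-en-1-yl]undecyloxy}dimethylsulfonium triflate | CCCCCCCCCC[C@H](O[S+](C)C)[C@@]1(O)[C@@H](OC(C)=O)C=C[C@H]1OC(C)=O.[O-]S(=O)(=O)C(F)(F)F
F6 | step 4 | trans-4-hydroxy-5-undecylidenecyclopent-2-en-1-yl pivalate | CCCCCCCCCC/C=C1\[C@H](O)C=C[C@H]1OC(=O)C(C)(C)C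
F7 | step 4 | cis-4-acetoxy-5-undecylidenecyclopent-2-en-1-yl pivalate | CCCCCCCCCC/C=C1\[C@@H](OC(C)=O)C=C[C@H]1OC(=O)C(C)(C)C
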